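Retrosynthesis (locants follow the icosatetraenoic acid chain C1–C20, with the second carboxyl carbon on C3 and the formyl carbon on C7): free the C4 hydroxyl last and open the anhydride ring (O, C1, C2, C3, carboxyl carbon on C3) to a diacid. Then cut C5–C6, then C3–C4 in the head, and C6=C7 and C8–C9 in the tail.
Enabling feature: C5 is a plain CH2 between the oxygen-bearing C4 and C6, the only hydrogen-bearing carbon of the C6=C7 enal. With one extra CO2H on C5 the head is a 3-silyloxy acid, which is an aldol product, and C6 can carry iodine. A C5 radical keeps its β-oxygen, whereas a C5 organometallic would expel it, so the radical can be joined to an alkenylnickel at C6.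
Forward: head 13 in six steps (imide, syn-aldol, silylation, debenzylation, oxidation, redox-active ester) and tail 18 in two steps (enolate allylation, iodoolefination). C5–C6 is formed by nickel-electrocatalytic decarboxylative alkenylation. Then follow auxiliary and acetal removal, tert-butyl ester cleavage, closure of the only ring, and desilylation.
Stereochemistry: C3 (S) and C4 (R) are set together in the boron aldol of the (S)-4-benzyloxazolidinone imide. The C10 and C14 alkenes come with (2E,6E)-farnesyl bromide. C6=C7 (E) comes from the iodoolefination, is retained in the coupling, and is also the thermodynamically preferred enal geometry.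

Key step: step 9

Remark: the free 4-hydroxy anhydride is taken to be isolable as drawn, because acyl transfer to the isomeric γ-lactone acid needs a strained bicyclo[2.2.1] tetrahedral intermediate. The hydroxyl is therefore unveiled in the last step.

Step 1
Reactants: 1 4-tert-butoxy-4-oxobutanoic acid (mono-tert-butyl succinate); 2 (S)-4-benzyl-1,3-oxazolidin-2-one
Product: 4 tert-butyl 4-[(4S)-4-benzyl-2-oxo-1,3-oxazolidin-3-yl]-4-oxobutanoate, via mixed pivalic anhydride 3 (not isolated)
Conditions: PivCl, Et3N, THF, −20 °C; then LiCl, 2, −20 °C to rt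
Reagents that add atoms: none
Why: Mixed-anhydride N-acylation of the oxazolidinone (LiCl/Et3N variant) should give the imide without going through the acid chloride of 1, which tends to collapse to succinic anhydride.

Step 2
Reactants: 4 imide; 5 3-(benzyloxy)propanal
Product: 8 tert-butyl (3S,4R)-3-{[(4S)-4-benzyl-2-oxo-1,3-oxazolidin-3-yl]carbonyl}-6-(benzyloxy)-4-hydroxyhexanoate, via dibutylboron Z-enolate 6 (not isolated), via boron aldolate 7 (not isolated)
Conditions: Bu2BOTf, i-Pr2NEt, CH2Cl2, −78 to 0 °C; 5, −78 to 0 °C; then pH 7 buffer, MeOH, H2O2, 0 °C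
Reagents that add atoms: none
Why: In this Evans boron syn-aldol the Z-enolate reacts through a Zimmerman–Traxler chair on the face away from the benzyl group, which should set C3 as S and C4 as R in one event, and the bulky tert-butyl ester keeps the new hydroxyl from lactonising.

Step 3
Reactants: 8 syn-aldol
Product: 9 tert-butyl (3S,4R)-3-{[(4S)-4-benzyl-2-oxo-1,3-oxazolidin-3-yl]carbonyl}-6-(benzyloxy)-4-(triethylsilyloxy)hexanoate
Conditions: TESOTf, 2,6-lutidine, CH2Cl2, −78 to 0 °C
Reagents that add atoms: triethylsilyl trifluoromethanesulfonate, CC[Si](CC)(CC)OS(=O)(=O)C(F)(F)F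
Why: Silyl triflate silylation of a hindered secondary alcohol under weakly basic conditions should proceed without retro-aldol, blocks lactonisation for the rest of the route, and installs a group that fluoride removes fast at the end.

Step 4
Reactants: 9 silyl ether
Product: 10 tert-butyl (3S,4R)-3-{[(4S)-4-benzyl-2-oxo-1,3-oxazolidin-3-yl]carbonyl}-6-hydroxy-4-(triethylsilyloxy)hexanoate
Conditions: H2 (1 atm), Pd/C, EtOAc, rt
Reagents that add atoms: none
Why: Hydrogenolysis of the benzyl ether is safe here because no alkene is present yet, the carbon-bound benzyl of the auxiliary is inert, and neutral EtOAc spares the silyl ether; 10 is oxidised at once to forestall δ-lactonisation onto the imide.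

Step 5
Reactants: 10 primary alcohol
Product: 12 (3R,4S)-4-{[(4S)-4-benzyl-2-oxo-1,3-oxazolidin-3-yl]carbonyl}-6-tert-butoxy-6-oxo-3-(triethylsilyloxy)hexanoic acid, via aldehyde 11 (not isolated)
Conditions: TEMPO (cat.), PhI(OAc)2, MeCN/pH 7 buffer, rt
Reagents that add atoms: water, O
Why: Oxoammonium-catalysed oxidation of a primary alcohol through the aldehyde hydrate to the acid is mild enough for the imide, the tert-butyl ester and the buffered silyl ether.

Step 6
Reactants: 12 acid
Product: 13 1,3-dioxoisoindolin-2-yl ester of 12 (redox-active ester)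
Conditions: N-hydroxyphthalimide, DIC, DMAP (cat.), CH2Cl2, rt
Reagents that add atoms: N-hydroxyphthalimide, O=C1c2ccccc2C(=O)N1O
Why: Carbodiimide (Steglich-type) esterification of the only free carboxyl group installs the electron-accepting handle, while the other two carboxyl carbons stay masked as imide and tert-butyl ester.

Step 7
Reactants: 14 1,1-dimethoxypropan-2-one; 15 (2E,6E)-farnesyl bromide
Product: 17 (5E,9E)-1,1-dimethoxy-6,10,14-trimethylpentadeca-5,9,13-trien-2-one, via lithium enolate 16 (not isolated)
Conditions: LDA, THF, −78 °C; 15, DMPU, −78 to −20 °C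
Reagents that add atoms: none
Why: Kinetic deprotonation takes place at the methyl group rather than the hindered acetal methine, and direct SN2 allylation with the primary allylic bromide should form C8–C9 with both alkene geometries kept.

Step 8
Reactants: 17 α-keto acetal
Product: 18 (1E,5E,9E)-2-(dimethoxymethyl)-1-iodo-6,10,14-trimethylpentadeca-1,5,9,13-tetraene
Conditions: CrCl2, CHI3, THF, 0 °C to rt
Reagents that add atoms: iodoform, IC(I)I
Why: In the Takai–Utimoto iodoolefination the geminal dichromium reagent adds to the inductively activated ketone and the anti-elimination should place iodine away from the branched dimethoxymethyl group (E), under neutral conditions that leave the acetal and the trisubstituted alkenes alone.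

Step 9
Reactants: 13 redox-active ester; 18 alkenyl iodide
Product: 20 tert-butyl (3S,4R,6E,10E,14E)-3-{[(4S)-4-benzyl-2-oxo-1,3-oxazolidin-3-yl]carbonyl}-7-(dimethoxymethyl)-11,15,19-trimethyl-4-(triethylsilyloxy)icosa-6,10,14,18-tetraenoate, via primary C5 radical 19 (not isolated)
Conditions: NiCl2·6H2O (cat.), 2,2'-bipyridine (cat.), AgNO3 (substoichiometric), DMF, Mg anode, reticulated vitreous carbon cathode, undivided cell, constant current, rt
Reagents that add atoms: none
Why: At the silver-coated cathode the bipyridine complex of divalent nickel is reduced to low-valent nickel, which inserts into the carbon–iodine bond of 18 with retention and also passes one electron to 13, whose radical anion loses phthalimide anion and CO2 to give radical 19; capture of 19 by the alkenylnickel gives a trivalent nickel species that forms C5–C6 by reductive elimination, the magnesium anode supplying the two electrons. The closest known reaction type is the nickel-electrocatalytic decarboxylative alkenylation of N-hydroxyphthalimide esters of primary acids with trisubstituted alkenyl iodides, which was developed on polyene terpenoid chains. No ring is closed and no stereocentre is made, and C3 and C4 lie beside the radical centre and should pass through unchanged. Cross-coupling over homo-coupling is secured because the two partners are activated differently (two-electron insertion for the sp2 iodide, one-electron transfer for the ester). The E geometry should be retained because the alkenylnickel is configurationally stable. The β-silyloxy group stays in place because carbon–oxygen β-scission of a radical is slow, and imide, tert-butyl ester, acetal, silyl ether and isolated alkenes are not reduced at the working potential.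

Step 10
Reactants: 20 coupled imide
Product: 23 tert-butyl (3S,4R,6E,10E,14E)-3-carboxy-7-formyl-11,15,19-trimethyl-4-(triethylsilyloxy)icosa-6,10,14,18-tetraenoate, via peroxy acid 21 (not isolated), via acetal acid 22 (not isolated)
Conditions: LiOH, H2O2, THF/H2O, 0 °C; Na2SO3; then dilute HCl to pH 4, 0 °C to rt
Reagents that add atoms: hydrogen peroxide, OO; water, O
Why: Hydroperoxide cleavage of the Evans imide attacks the exocyclic carbonyl without epimerising C3 while the enal is still masked against peroxide, and after the sulfite quench the allylic dimethyl acetal hydrolyses at mild pH in water, which traps the oxocarbenium ion before the polyene can and favours the E enal.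

Step 11
Reactants: 23 mono acid
Product: 25 (3S,4R,6E,10E,14E)-3-carboxy-7-formyl-11,15,19-trimethyl-4-(triethylsilyloxy)icosa-6,10,14,18-tetraenoic acid, via bis(trimethylsilyl) ester 24 (not isolated)
Conditions: TMSOTf, 2,6-lutidine, CH2Cl2, 0 °C; then pH 5 buffer
Reagents that add atoms: none
Why: Silyl triflate-mediated tert-butyl ester cleavage (carbonyl silylation, then loss of 2-methylpropene to the hindered base) avoids protic acid, so the polyene and the silyl ether should survive, and the labile trimethylsilyl esters fall off on buffered work-up.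

Step 12
Reactants: 25 diacid
Product: 26 (3S)-3-[(1R,3E,7E,11E)-4-formyl-8,12,16-trimethyl-1-(triethylsilyloxy)heptadeca-3,7,11,15-tetraen-1-yl]oxolane-2,5-dione
Conditions: DCC, CH2Cl2, 0 °C; filtration
Reagents that add atoms: none
Why: In this carbodiimide dehydration of a succinic acid the O-acylisourea of one carboxyl is attacked by the other in a 5-exo-trig closure, under neutral and water-free conditions that should leave the enal, the silyl ether and the C3 configuration intact.

Step 13
Reactants: 26 silyl-protected anhydride
Product: 27 target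
Conditions: HF·pyridine, pyridine, THF, 0 °C
Reagents that add atoms: none
Why: Buffered, water-free fluoride desilylation of a triethylsilyl ether is fast at 0 °C and uses no nucleophilic solvent, so the anhydride ring, the enal and both stereocentres should persist.

Compound list
1 | 4-tert-butoxy-4-oxobutanoic acid | CC(C)(C)OC(=O)CCC(=O)O | starting material
2 | (S)-4-benzyl-1,3-oxazolidin-2-one | O=C1OC[C@H](Cc2ccccc2)N1 | starting material
3 | mixed pivalic anhydride of 1 | CC(C)(C)OC(=O)CCC(=O)OC(=O)C(C)(C)C | intermediate
4 | tert-butyl 4-[(4S)-4-benzyl-2-oxo-1,3-oxazolidin-3-yl]-4-oxobutanoate | CC(C)(C)OC(=O)CCC(=O)N1[C@@H](Cc2ccccc2)COC1=O | intermediate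
5 | 3-(benzyloxy)propanal | O=CCCOCc1ccccc1 | starting material
6 | dibutylboron Z-enolate of 4 | CCCCB(CCCC)O/C(=C\CC(=O)OC(C)(C)C)N1[C@@H](Cc2ccccc2)COC1=O | intermediate
7 | dibutylboron aldolate | c1ccccc1COCC[C@@H](OB(CCCC)CCCC)[C@H](CC(=O)OC(C)(C)C)C(=O)N1[C@@H](Cc2ccccc2)COC1=O | intermediate
8 | (3S,4R) syn-aldol | c1ccccc1COCC[C@@H](O)[C@H](CC(=O)OC(C)(C)C)C(=O)N1[C@@H](Cc2ccccc2)COC1=O | intermediate
9 | triethylsilyl ether of 8 | c1ccccc1COCC[C@@H](O[Si](CC)(CC)CC)[C@H](CC(=O)OC(C)(C)C)C(=O)N1[C@@H](Cc2ccccc2)COC1=O | intermediate
10 | primary alcohol | OCC[C@@H](O[Si](CC)(CC)CC)[C@H](CC(=O)OC(C)(C)C)C(=O)N1[C@@H](Cc2ccccc2)COC1=O | intermediate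
11 | aldehyde | O=CC[C@@H](O[Si](CC)(CC)CC)[C@H](CC(=O)OC(C)(C)C)C(=O)N1[C@@H](Cc2ccccc2)COC1=O | intermediate
12 | (3R,4S) 3-silyloxy acid | OC(=O)C[C@@H](O[Si](CC)(CC)CC)[C@H](CC(=O)OC(C)(C)C)C(=O)N1[C@@H](Cc2ccccc2)COC1=O | intermediate
13 | N-hydroxyphthalimide ester of 12 | O=C(C[C@@H](O[Si](CC)(CC)CC)[C@H](CC(=O)OC(C)(C)C)C(=O)N1[C@@H](Cc2ccccc2)COC1=O)ON1C(=O)c2ccccc2C1=O | intermediate
14 | 1,1-dimethoxypropan-2-one | CC(=O)C(OC)OC | starting material
15 | (2E,6E)-farnesyl bromide | CC(C)=CCC/C(C)=C/CC/C(C)=C/CBr | starting material
16 | lithium enolate of 14 | [Li]OC(=C)C(OC)OC | intermediate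
17 | (5E,9E)-1,1-dimethoxy-6,10,14-trimethylpentadeca-5,9,13-trien-2-one | CC(C)=CCC/C(C)=C/CC/C(C)=C/CCC(=O)C(OC)OC | intermediate
18 | (1E,5E,9E)-2-(dimethoxymethyl)-1-iodo-6,10,14-trimethylpentadeca-1,5,9,13-tetraene | CC(C)=CCC/C(C)=C/CC/C(C)=C/CC/C(C(OC)OC)=C\I | intermediate
19 | primary C5 radical | [CH2][C@@H](O[Si](CC)(CC)CC)[C@H](CC(=O)OC(C)(C)C)C(=O)N1[C@@H](Cc2ccccc2)COC1=O | intermediate
20 | coupled imide acetal | CC(C)=CCC/C(C)=C/CC/C(C)=C/CC/C(C(OC)OC)=C\C[C@@H](O[Si](CC)(CC)CC)[C@H](CC(=O)OC(C)(C)C)C(=O)N1[C@@H](Cc2ccccc2)COC1=O | intermediate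
21 | peroxy acid | CC(C)=CCC/C(C)=C/CC/C(C)=C/CC/C(C(OC)OC)=C\C[C@@H](O[Si](CC)(CC)CC)[C@H](CC(=O)OC(C)(C)C)C(=O)OO | intermediate
22 | acetal acid | CC(C)=CCC/C(C)=C/CC/C(C)=C/CC/C(C(OC)OC)=C\C[C@@H](O[Si](CC)(CC)CC)[C@H](CC(=O)OC(C)(C)C)C(=O)O | intermediate
23 | enal mono acid mono tert-butyl ester | CC(C)=CCC/C(C)=C/CC/C(C)=C/CC/C(C=O)=C\C[C@@H](O[Si](CC)(CC)CC)[C@H](CC(=O)OC(C)(C)C)C(=O)O | intermediate
24 | bis(trimethylsilyl) ester | CC(C)=CCC/C(C)=C/CC/C(C)=C/CC/C(C=O)=C\C[C@@H](O[Si](CC)(CC)CC)[C@H](CC(=O)O[Si](C)(C)C)C(=O)O[Si](C)(C)C | intermediate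
25 | silyl-protected enal diacid | CC(C)=CCC/C(C)=C/CC/C(C)=C/CC/C(C=O)=C\C[C@@H](O[Si](CC)(CC)CC)[C@H](CC(=O)O)C(=O)O | intermediate
26 | silyl-protected anhydride | CC(C)=CCC/C(C)=C/CC/C(C)=C/CC/C(C=O)=C\C[C@@H](O[Si](CC)(CC)CC)[C@@H]1CC(=O)OC1=O | intermediate
27 | target | CC(C)=CCC/C(C)=C/CC/C(C)=C/CC/C(C=O)=C\C[C@@H](O)[C@@H]1CC(=O)OC1=O | target

Total step count: 13. Longest linear sequence: 11 (steps 1–6, then 9–13).

Steps most likely to fail

Step 9. The C5 radical may be lost to hydrogen abstraction or over-reduction, the alkenyl partner may dimerise or be protodehalogenated, or the electrodes may passivate. The fallback replaces the cross-electrophile electrolysis by a redox-neutral coupling with a preformed nucleophile. It sets out from 18, which is turned by iodine–lithium exchange (t-BuLi, Et2O, −78 °C) and ZnCl2 into the alkenylzinc chloride F2. F2 is coupled with 13 under Ni(acac)2 and 2,2'-bipyridine in THF/DMF at rt (thermal decarboxylative alkenylation), and the route is rejoined at 20.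

Step 8. Addition of the dichromium reagent to a ketone may be sluggish, and control of the alkene geometry may be poor. The fallback sets out from 17 and uses a boron–Wittig olefination. Lithiated bis(pinacolatoboryl)methane (from CH2(Bpin)2 and LiTMP, THF, −78 °C to rt) should give the alkenyl pinacol boronate F1, with boron away from the branched acetal. Stereoretentive iododeboronation follows (NaOH, then iodine added slowly, THF, 0 °C, so that the boronate consumes it before the alkenes can), and the route is rejoined at 18.

Step 13. Once the hydroxyl is free it may transfer onto the ring carbonyl to give the lactone acid, and fluoride or adventitious water may open the anhydride. The fallback reverses the order of events. It sets out from 25, which is desilylated with Et3N·3HF in the presence of excess Et3N (MeCN, 0 °C), so that the product is held as the non-electrophilic bis(triethylammonium) hydroxy dicarboxylate F3. DCC is then added at −20 °C, where the neighbouring carboxylate should outrun the neutral hydroxyl in attacking the O-acylisourea. The ring closes last and the route is rejoined directly at 27.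

Further compounds
F1 | step 8 | (E)-alkenyl pinacol boronate corresponding to 18 | CC(C)=CCC/C(C)=C/CC/C(C)=C/CC/C(C(OC)OC)=C\B1OC(C)(C)C(C)(C)O1
F2 | step 9 | (E)-alkenylzinc chloride derived from 18 | CC(C)=CCC/C(C)=C/CC/C(C)=C/CC/C(C(OC)OC)=C\[Zn]Cl
F3 | step 13 | bis(triethylammonium) salt of the 4-hydroxy diacid | CC(C)=CCC/C(C)=C/CC/C(C)=C/CC/C(C=O)=C\C[C@@H](O)[C@H](CC(=O)[O-])C(=O)[O-].CC[NH+](CC)CC.CC[NH+](CC)CC
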